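## The problem

The target (25) joins a 2-methyl-1,4-benzoquinone through one CH2 group to a trans-decalin, numbered here as a decahydronaphthalene: C-1 bears the 2-carboxyethyl chain, C-2 the isopropylidene, C-4a is the ring-fusion CH, C-5 the quaternary carbon with methyl and quinonylmethyl, C-6 a CH–CH3 and C-8a the angular methyl carbon, with ring A made of C-1 to C-4, C-4a and C-8a and ring B of C-4a to C-8 and C-8a. Five contiguous stereocentres (C-6, C-5, C-4a, C-8a, C-1) must be set, two of them quaternary. In the chair–chair form the methyls at C-5 and C-8a are 1,3-diaxial on one face, the hydrogens at C-4a and C-1 are axial on the other, and the arylmethyl (C-5), the methyl (C-6) and the chain (C-1) are equatorial. All five centres lie in one rigid bicycle, so one element of chirality can control the rest if the rings close through ordered transition states; only the C-6 methyl offers no handle and must be reached indirectly. The C-2 isopropylidene is a tetrasubstituted exocyclic alkene that eclipses the equatorial C-1 chain, so it is best made late from a C-2 carbonyl, and while that carbonyl exists C-1 can epimerise, though toward the wanted equatorial isomer. The quinone will not survive organometallic reagents, low-valent metals or hydrogenation and is carried as the hydroquinone dimethyl ether, an electron-rich arene two bonds from C-5 that can compete for a cation there; the acid is also carried masked, and the isopropylidene rules out strong acid and unselective hydrogenation at the end. The enabling feature is the sequence C-6, C-5, C-4a, C-8a, C-1, C-2, in which a fully substituted C-5 lies next to a carbon (C-6) whose methyl can stand in for oxygen, a methyl-bearing quaternary C-8a is 1,3 to C-5 and an sp2 C-2 is next to C-1: these are the positions of an epoxide, of the substituted carbon of an (E)-alkene and of an enol ether in an open chain, and the anti relationships around C-5, C-4a, C-8a and C-1 are those left by a chair–chair cation–olefin cyclisation.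

## Retrosynthesis

**25 from 24 from 23 (aryl O–CH3 bonds and oxidation level only, no skeletal bond cut).** The quinone is unmasked last by oxidative demethylation of dimethyl ether 24, and the acid comes from primary alcohol 23. The quinone and the free acid are the groups least tolerant of the earlier chemistry, whereas two aryl methyl ethers and one benzyl ether pass through every step. The forward reactions must oxidise a primary alcohol and then an arene without touching the isopropylidene.

**23 from 22 from 21 from 20 (C-6–CH3 bond).** The equatorial C-6 methyl is traced to exocyclic alkene 22, to ketone 21 and to equatorial alcohol 20. This cut is preferred over carrying the methyl in from the start because C-6 then becomes the carbinol carbon of an epoxide. The forward hydrogenation must add hydrogen to the face opposite the axial C-5 methyl, which leaves the new methyl equatorial; the same operation is meant to remove the benzyl group.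

**20 from 19 (C-2=C exocyclic bond).** The isopropylidene is cut to the C-2 ketone of 19 and a three-carbon ketone partner in a mixed reductive carbonyl coupling. A C-2 carbonyl is what an enol ether terminator leaves behind, so no functional group has to be moved. Doing this before the C-6 hydroxyl is oxidised means only one carbonyl is present. The chain is a benzyl ether and not an ester because low-valent titanium would couple a keto ester.

**19 from 18 (C-4a–C-5 and C-1–C-8a, the key cut).** Each of these bonds joins a carbon that can carry a cation (C-5, C-8a) to an alkene CH. Cutting the ring-fusion bond or a bond at C-6 would leave a cyclic precursor that still holds most of the stereocentres. The chosen cut gives the unbranched chain 18, whose only stereogenic units are one epoxide and two double-bond geometries. The forward step must open the epoxide at its substituted carbon with anti participation of the (E)-alkene, pass through two chairs, and end at the (Z)-enol ether carbon in preference to proton loss or capture by the arene.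

**18 from 17 from 15 + 16; 15 from 12 + 13.** The enol ether is cut at Si–O and C–H to enone 17 (1,4-hydrosilylation). Direct enolisation of the saturated ketone was rejected because both α-positions are CH2 groups, so neither regiochemistry nor geometry could be controlled. Enone 17 is cut at its C=C bond into β-keto phosphonate 15 and aldehyde 16, and 15 is cut at the allylic C–C bond into bromide 12 and phosphonate 13. The precursors are an allylic bromide and two purchasable three- and four-carbon pieces. The forward steps must leave the epoxide alone and give the (E)-enone and then the (Z)-enol ether.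

**12 from 10 from 9 from 8.** Bromide 12 comes from alcohol 10 and this from allylic acetate 9; the acetate is kept until after the epoxidation because it deactivates the neighbouring alkene. The epoxide of 9 is cut to the (E)-alkene of 8. Direct oxygen transfer is required: dihydroxylation followed by closure through the secondary sulfonate would invert one centre and exchange methyl and arylmethyl at the stereogenic quaternary carbon. The forward reaction must select the terminal alkene and the face that gives the (R,R)-epoxide.

**8 from 3 + 6; 6 from 5 from 4; 3 from 2 from 1.** The aryl–CH2 bond is cut to aryl bromide 3, used as its Grignard reagent 7, and allylic bromide 6. Bromide 6 comes from geranyl acetate 4 by oxidation of the terminal (E)-methyl to alcohol 5. This places the arylmethyl trans to the chain on the alkene, hence trans on the epoxide and equatorial at C-5. Aryl bromide 3 comes from phenol 1 by ortho-bromination to 2 and O-methylation. The starting materials 1, 4, 13 and 16 are simple commercial compounds.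

## Roads not taken

Alternative 1: The C-5 methyl is traced to a cyclopropane methylene that bridges C-5 and C-4a. In the forward sense Et2Zn and CH2I2 cyclopropanate the tetrasubstituted C-4a=C-5 double bond of allylic alcohol A1 from the face of its C-4 hydroxyl and give cyclopropyl carbinol A2. Oxidation of the carbinol and dissolving-metal opening of the cyclopropane bond to C-4a would then release the methyl and set the ring fusion.
Merits: hydroxyl-directed zinc carbenoid delivery is a dependable way to set a quaternary methyl, the bicyclic core of A1 could be built by annulation chemistry that is available in enantiopure form, and no cation is generated near the arene.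
Weak points: the alkene of A1 is tetrasubstituted and slow to react. A2 carries an oxygen at C-4 that must be removed and a ketal at C-1, so the chain and the isopropylidene on the unfunctionalised C-2 must be built by a long linear sequence. The C-6 methyl of A1 would have been set earlier by an alkylation of uncertain facial selectivity.
Comparison: this road is better in certainty of absolute configuration and in avoiding arene participation. The chosen plan sets against it two rings and four stereocentres in one step, and the product 19 with ring A functionalised exactly where needed.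

Alternative 2: Three C–C bonds of the aromatic ring are cut. In the forward sense the terminal alkyne of propargyl decalin A3, which sits on the CH2 group at C-5, reacts with the Fischer carbene complex pentacarbonyl[(2E)-1-methoxybut-2-en-1-ylidene]chromium A4 in a Dötz benzannulation and gives the 4-methoxyphenol methyl ester A5.
Merits: the arene is made last, so it cannot interfere with any cationic step. The regiochemistry is reliable, with the larger alkyne substituent ending next to the phenol. A5 is only an oxidation and a hydrolysis from the target, and a 4-methoxyphenol oxidises more easily than a dimethyl ether.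
Weak points: the cut does not simplify the decalin, so alkyne A3 still needs all five stereocentres and the isopropylidene. The alkyne sits on a neopentyl position next to a quaternary carbon, and carbene complex A4 is consumed in stoichiometric amount, so chromium waste accompanies a late intermediate.
Comparison: in the handling of the aromatic ring this road is better. It is, however, an endgame that would have to be grafted onto a decalin synthesis with extra steps. The chosen plan brings the arene in by one copper-catalysed coupling and relies on the equatorial position of the arylmethyl to keep it out of the cation chemistry.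

Alternative 3: The C-4a–C-8a and C-1–C-2 bonds are cut. In the forward sense trienal A6, in which an (E)-enal with C-8a as its β-carbon is linked through C-8, C-7, C-6 and C-5 to an (E)-vinylallene, undergoes an intramolecular Diels–Alder reaction, thermally or with a Lewis acid, and gives octalin aldehyde A7.
Merits: both rings and the centres C-4a, C-8a and C-1 form in one step. The isopropylidene arrives with the allene and the C-6 methyl is already at its final oxidation level, so far fewer corrections follow than in the chosen plan, which spends five steps on C-2 and C-6.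
Weak points: the open-chain substrate A6 must already hold the vicinal C-5 and C-6 stereocentres. Its β,β-disubstituted enal, which must form a quaternary carbon, is a poor dienophile. The trans fusion needs one particular endo/exo and facial combination, controlled only by C-5. A7 contains a 1,3-diene whose ring alkene must be saturated without moving the isopropylidene, and its aldehyde needs a two-carbon extension.
Comparison: this road is better in step economy after ring formation. The chosen plan sets against it the precursor 18 with a single stereogenic unit made by catalytic asymmetric epoxidation and a ring-forming step of predictable stereochemistry.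

Key step: step 12

Remark on the chemistry: the carboxyl group is carried as a benzyl-protected primary alcohol and the enol ether as its triethylsilyl derivative; geranyl acetate, 3-(benzyloxy)propanal and dimethyl (2-oxopropyl)phosphonate are taken as purchasable.

## Steps

Step 1
Reactants: 1 4-methoxy-2-methylphenol
Product: 2 2-bromo-4-methoxy-6-methylphenol
Conditions: NBS, MeCN, 0 °C
Reagents that add atoms: N-bromosuccinimide, O=C1CCC(=O)N1Br
Why: Electrophilic aromatic bromination; the free hydroxyl outranks methoxy and methyl as director, its para position is occupied, and the only free ortho position takes the bromine.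

Step 2
Reactants: 2 2-bromo-4-methoxy-6-methylphenol
Product: 3 1-bromo-2,5-dimethoxy-3-methylbenzene
Conditions: MeI, K2CO3, acetone, reflux
Reagents that add atoms: iodomethane, CI
Why: Williamson ether synthesis on the phenoxide; nothing else in the molecule is alkylated under carbonate.

Step 3
Reactants: 4 geranyl acetate [(2E)-3,7-dimethylocta-2,6-dien-1-yl acetate]
Product: 5 (2E,6E)-8-hydroxy-3,7-dimethylocta-2,6-dien-1-yl acetate
Conditions: SeO2 (cat.), t-BuOOH, salicylic acid (cat.), CH2Cl2, 23 °C
Reagents that add atoms: tert-butyl hydroperoxide, CC(C)(C)OO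
Why: Selenium dioxide allylic oxidation (ene reaction, then [2,3]-sigmatropic shift) attacks the terminal alkene, which the acetate does not deactivate, and by its usual preference oxidises the methyl trans to the chain, giving the (E)-allylic alcohol.

Step 4
Reactants: 5 (2E,6E)-8-hydroxy-3,7-dimethylocta-2,6-dien-1-yl acetate
Product: 6 (2E,6E)-8-bromo-3,7-dimethylocta-2,6-dien-1-yl acetate
Conditions: CBr4, PPh3, CH2Cl2, 0 °C
Reagents that add atoms: tetrabromomethane, BrC(Br)(Br)Br
Why: Appel bromination of a primary allylic alcohol under neutral conditions; the acetate and both alkene geometries are untouched.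

Step 5
Reactants: 3 1-bromo-2,5-dimethoxy-3-methylbenzene; 6 (2E,6E)-8-bromo-3,7-dimethylocta-2,6-dien-1-yl acetate
Product: 8 (2E,6E)-8-(2,5-dimethoxy-3-methylphenyl)-3,7-dimethylocta-2,6-dien-1-yl acetate, via arylmagnesium bromide 7 (not isolated)
Conditions: 3, Mg, THF, 50 °C; then 6, Li2CuCl4 (5 mol %), THF, −40 °C
Reagents that add atoms: none
Why: Copper-catalysed coupling of an aryl Grignard reagent with a primary allylic bromide; at low temperature the cuprate formed in the flask substitutes the bromide at its CH2 carbon much faster than it attacks the acetate, and the (E)-geometry is kept.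

Step 6
Reactants: 8 (2E,6E)-8-(2,5-dimethoxy-3-methylphenyl)-3,7-dimethylocta-2,6-dien-1-yl acetate
Product: 9 (2E)-5-{(2R,3R)-3-[(2,5-dimethoxy-3-methylphenyl)methyl]-3-methyloxiran-2-yl}-3-methylpent-2-en-1-yl acetate
Conditions: D-fructose-derived ketone (1,2:4,5-di-O-isopropylidene-β-D-erythro-2,3-hexodiulo-2,6-pyranose, 30 mol %), KHSO5, K2CO3, Bu4NHSO4, MeCN/CH2(OMe)2–aq. buffer (pH 10.5), 0 °C
Reagents that add atoms: potassium peroxymonosulfate, [K+].[O-]S(=O)(=O)OO
Why: Shi asymmetric epoxidation; the chiral dioxirane transfers oxygen in one step to the electron-richer 6,7-alkene (the 2,3-alkene is deactivated by the allylic acetate) through the spiro transition state that gives (R,R)-epoxides from (E)-trisubstituted alkenes. Syn transfer keeps the arylmethyl trans to the chain on the oxirane.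

Step 7
Reactants: 9 (2E)-5-{(2R,3R)-3-[(2,5-dimethoxy-3-methylphenyl)methyl]-3-methyloxiran-2-yl}-3-methylpent-2-en-1-yl acetate
Product: 10 (2E)-5-{(2R,3R)-3-[(2,5-dimethoxy-3-methylphenyl)methyl]-3-methyloxiran-2-yl}-3-methylpent-2-en-1-ol
Conditions: K2CO3, MeOH, 0 → 23 °C
Reagents that add atoms: none
Why: Base-catalysed transesterification of the acetate; a trisubstituted epoxide is inert to methoxide at this temperature.

Step 8
Reactants: 10 (2E)-5-{(2R,3R)-3-[(2,5-dimethoxy-3-methylphenyl)methyl]-3-methyloxiran-2-yl}-3-methylpent-2-en-1-ol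
Product: 12 (2R,3R)-3-[(3E)-5-bromo-3-methylpent-3-en-1-yl]-2-[(2,5-dimethoxy-3-methylphenyl)methyl]-2-methyloxirane, via allylic mesylate 11 (not isolated)
Conditions: MsCl, Et3N, THF, −40 °C; then LiBr, THF, 0 °C
Reagents that add atoms: lithium bromide, [Li+].[Br-]
Why: Sulfonylation of the primary allylic alcohol and SN2 displacement by bromide in the same flask; the conditions are non-acidic, so the epoxide should survive.

Step 9
Reactants: 12 (2R,3R)-3-[(3E)-5-bromo-3-methylpent-3-en-1-yl]-2-[(2,5-dimethoxy-3-methylphenyl)methyl]-2-methyloxirane; 13 dimethyl (2-oxopropyl)phosphonate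
Product: 15 dimethyl [(5E)-8-{(2R,3R)-3-[(2,5-dimethoxy-3-methylphenyl)methyl]-3-methyloxiran-2-yl}-6-methyl-2-oxooct-5-en-1-yl]phosphonate, via phosphonate dianion 14 (not isolated)
Conditions: 13, NaH, THF, 0 °C; n-BuLi, 0 °C; then 12, 0 °C
Reagents that add atoms: none
Why: Alkylation of a β-keto phosphonate 1,3-dianion, which reacts at its more basic terminal carbon; the primary allylic bromide is a far better electrophile than the hindered epoxide.

Step 10
Reactants: 15 dimethyl [(5E)-8-{(2R,3R)-3-[(2,5-dimethoxy-3-methylphenyl)methyl]-3-methyloxiran-2-yl}-6-methyl-2-oxooct-5-en-1-yl]phosphonate; 16 3-(benzyloxy)propanal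
Product: 17 (3E,8E)-1-(benzyloxy)-11-{(2R,3R)-3-[(2,5-dimethoxy-3-methylphenyl)methyl]-3-methyloxiran-2-yl}-9-methylundeca-3,8-dien-5-one
Conditions: Ba(OH)2·8H2O, THF/H2O (40:1), 23 °C
Reagents that add atoms: none
Why: Horner–Wadsworth–Emmons olefination of a stabilised keto phosphonate, which gives the (E)-enone; the mild hydroxide base avoids β-elimination of the benzyloxy aldehyde and leaves the epoxide intact.

Step 11
Reactants: 17 (3E,8E)-1-(benzyloxy)-11-{(2R,3R)-3-[(2,5-dimethoxy-3-methylphenyl)methyl]-3-methyloxiran-2-yl}-9-methylundeca-3,8-dien-5-one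
Product: 18 {[(4Z,8E)-1-(benzyloxy)-11-{(2R,3R)-3-[(2,5-dimethoxy-3-methylphenyl)methyl]-3-methyloxiran-2-yl}-9-methylundeca-4,8-dien-5-yl]oxy}triethylsilane
Conditions: Et3SiH, RhH(PPh3)4 (1 mol %), PhMe, 50 °C
Reagents that add atoms: triethylsilane, CC[SiH](CC)CC
Why: Rhodium-catalysed 1,4-hydrosilylation of an enone; silicon goes to oxygen and hydrogen to the β-carbon, so the enol ether can only form toward the former alkene carbon. Addition across the s-cis enone maps onto the (Z)-geometry; the isolated trisubstituted alkene and the epoxide do not react.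

Step 12
Reactants: 18 {[(4Z,8E)-1-(benzyloxy)-11-{(2R,3R)-3-[(2,5-dimethoxy-3-methylphenyl)methyl]-3-methyloxiran-2-yl}-9-methylundeca-4,8-dien-5-yl]oxy}triethylsilane
Product: 19 (1S,4aS,5R,6R,8aR)-1-[3-(benzyloxy)propyl]-5-[(2,5-dimethoxy-3-methylphenyl)methyl]-6-hydroxy-5,8a-dimethyloctahydronaphthalen-2(1H)-one
Conditions: MeAlCl2 (2 equiv), CH2Cl2, −94 → −78 °C; then Et3N, MeOH; 1 M HCl, THF, 0 °C (work-up)
Reagents that add atoms: none
Why: This is a Lewis acid-promoted epoxy-polyene cyclisation terminated by a silyl enol ether, a known reaction type. MeAlCl2 binds the epoxide oxygen, and the C–O bond at the fully substituted carbon lengthens as the CH carbon of the (E)-alkene attacks from the rear; this closes ring B (6-endo on the alkene, with the breaking C–O bond outside the new ring) and sets C-5 with inversion together with C-4a. The tertiary C-8a cation is then taken by the nucleophilic carbon of the (Z)-enol ether through a second chair, closing ring A (6-endo) and setting C-8a and C-1; loss of the silyl group from the oxocarbenium ion leaves the C-2 ketone, and the acidic work-up frees the C-6 hydroxyl from any transferred silyl group. At C-5 the epoxide methyl, cis to the chain, becomes axial and the arylmethyl equatorial. At C-4a and C-8a, anti addition across the (E)-alkene gives the trans ring fusion. At C-1 the (Z)-geometry places the chain equatorial with its hydrogen anti to the angular methyl, and this centre is also α to the ketone, where the equatorial isomer is the stable one. The absolute sense comes from the (R)-configured C-6, whose C–O bond lies equatorial in the first chair. The step needs alkene participation to beat 1,2-hydride shift and capture by the arene, and the second closure to beat proton loss; the concerted anti-periplanar opening at low temperature, the equatorial arylmethyl that cannot reach C-8a without a boat, and the enol ether as the strongest π-nucleophile present should secure this.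

Step 13
Reactants: 19 (1S,4aS,5R,6R,8aR)-1-[3-(benzyloxy)propyl]-5-[(2,5-dimethoxy-3-methylphenyl)methyl]-6-hydroxy-5,8a-dimethyloctahydronaphthalen-2(1H)-one
Product: 20 (1S,4aS,5R,6R,8aS)-1-[3-(benzyloxy)propyl]-5-[(2,5-dimethoxy-3-methylphenyl)methyl]-5,8a-dimethyl-2-(propan-2-ylidene)decahydronaphthalen-6-ol (locants as in 19)
Conditions: TiCl3(DME)1.5, Zn–Cu, DME, reflux; then 19 and acetone (excess), slow addition, reflux
Reagents that add atoms: acetone, CC(C)=O
Why: Mixed McMurry coupling; low-valent titanium couples the ketyl of 19 with that of acetone and deoxygenates the pinacolate to the tetrasubstituted alkene. Hydroxyl, benzyl ether and aryl ethers are tolerated, and C-1 is not endangered because its equatorial configuration is the stable one while the ketone is still present.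

Step 14
Reactants: 20 (1S,4aS,5R,6R,8aS)-1-[3-(benzyloxy)propyl]-5-[(2,5-dimethoxy-3-methylphenyl)methyl]-5,8a-dimethyl-2-(propan-2-ylidene)decahydronaphthalen-6-ol
Product: 21 (1S,4aS,5R,8aS)-1-[3-(benzyloxy)propyl]-5-[(2,5-dimethoxy-3-methylphenyl)methyl]-5,8a-dimethyl-2-(propan-2-ylidene)decahydronaphthalen-6-one (locants as in 19)
Conditions: Dess–Martin periodinane, NaHCO3, CH2Cl2, 23 °C
Reagents that add atoms: none
Why: Dess–Martin oxidation of a hindered secondary alcohol under buffered, non-acidic conditions that do not move the isopropylidene.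

Step 15
Reactants: 21 (1S,4aS,5R,8aS)-1-[3-(benzyloxy)propyl]-5-[(2,5-dimethoxy-3-methylphenyl)methyl]-5,8a-dimethyl-2-(propan-2-ylidene)decahydronaphthalen-6-one
Product: 22 (1S,4aS,5R,8aS)-1-[3-(benzyloxy)propyl]-5-[(2,5-dimethoxy-3-methylphenyl)methyl]-5,8a-dimethyl-6-methylidene-2-(propan-2-ylidene)decahydronaphthalene (locants as in 19)
Conditions: Ph3PCH3Br, KOt-Bu, PhMe, 90 °C
Reagents that add atoms: methyltriphenylphosphonium bromide, C[P+](c1ccccc1)(c1ccccc1)c1ccccc1.[Br-]
Why: Wittig methylenation under forcing conditions, as used for ketones next to a quaternary carbon; enolisation can only occur toward C-7, which is not a stereocentre.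

Step 16
Reactants: 22 (1S,4aS,5R,8aS)-1-[3-(benzyloxy)propyl]-5-[(2,5-dimethoxy-3-methylphenyl)methyl]-5,8a-dimethyl-6-methylidene-2-(propan-2-ylidene)decahydronaphthalene
Product: 23 3-{(1S,4aR,5S,6R,8aR)-5-[(2,5-dimethoxy-3-methylphenyl)methyl]-5,6,8a-trimethyl-2-(propan-2-ylidene)decahydronaphthalen-1-yl}propan-1-ol
Conditions: H2 (1 atm), 10 % Pd/C, EtOAc, 23 °C
Reagents that add atoms: none
Why: Heterogeneous catalytic hydrogenation with hydrogenolysis of the benzyl ether; the face of the exocyclic alkene syn to the axial C-5 methyl is blocked, so hydrogen should add from the other face and leave the C-6 methyl equatorial (6R). The tetrasubstituted isopropylidene is not expected to be reduced at 1 atm.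

Step 17
Reactants: 23 3-{(1S,4aR,5S,6R,8aR)-5-[(2,5-dimethoxy-3-methylphenyl)methyl]-5,6,8a-trimethyl-2-(propan-2-ylidene)decahydronaphthalen-1-yl}propan-1-ol
Product: 24 3-{(1S,4aR,5S,6R,8aR)-5-[(2,5-dimethoxy-3-methylphenyl)methyl]-5,6,8a-trimethyl-2-(propan-2-ylidene)decahydronaphthalen-1-yl}propanoic acid
Conditions: TEMPO (20 mol %), PhI(OAc)2, MeCN/H2O (1:1), 23 °C
Reagents that add atoms: water, O
Why: Oxoammonium-mediated oxidation of a primary alcohol to the aldehyde and, through its hydrate, to the acid; the conditions are non-acidic and chlorine-free, so the tetrasubstituted alkene and the arene should be left alone.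

Step 18
Reactants: 24 3-{(1S,4aR,5S,6R,8aR)-5-[(2,5-dimethoxy-3-methylphenyl)methyl]-5,6,8a-trimethyl-2-(propan-2-ylidene)decahydronaphthalen-1-yl}propanoic acid
Product: 25 3-{(1S,4aR,5S,6R,8aR)-5,6,8a-trimethyl-5-[(5-methyl-3,6-dioxocyclohexa-1,4-dien-1-yl)methyl]-2-(propan-2-ylidene)decahydronaphthalen-1-yl}propanoic acid
Conditions: (NH4)2Ce(NO3)6, MeCN/H2O (2:1), 0 °C
Reagents that add atoms: water, O
Why: Oxidative demethylation of a 1,4-dimethoxyarene by tetravalent cerium (two one-electron oxidations, water adds, methanol leaves); the reaction is fast at 0 °C, so the acid and the isopropylidene should be untouched.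

## Compound list

1 | 4-methoxy-2-methylphenol | COc1ccc(O)c(C)c1 | starting material
2 | 2-bromo-4-methoxy-6-methylphenol | COc1cc(C)c(O)c(Br)c1 | intermediate
3 | 1-bromo-2,5-dimethoxy-3-methylbenzene | COc1cc(C)c(OC)c(Br)c1 | intermediate
4 | geranyl acetate, (2E)-3,7-dimethylocta-2,6-dien-1-yl acetate | CC(C)=CCC/C(C)=C/COC(C)=O | starting material
5 | (2E,6E)-8-hydroxy-3,7-dimethylocta-2,6-dien-1-yl acetate | CC(=O)OC/C=C(C)/CC/C=C(C)/CO | intermediate
6 | (2E,6E)-8-bromo-3,7-dimethylocta-2,6-dien-1-yl acetate | CC(=O)OC/C=C(C)/CC/C=C(C)/CBr | intermediate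
7 | (2,5-dimethoxy-3-methylphenyl)magnesium bromide | COc1cc(C)c(OC)c([Mg]Br)c1 | intermediate
8 | (2E,6E)-8-(2,5-dimethoxy-3-methylphenyl)-3,7-dimethylocta-2,6-dien-1-yl acetate | COc1cc(C)c(OC)c(C/C(C)=C/CC/C(C)=C/COC(C)=O)c1 | intermediate
9 | (2E)-5-{(2R,3R)-3-[(2,5-dimethoxy-3-methylphenyl)methyl]-3-methyloxiran-2-yl}-3-methylpent-2-en-1-yl acetate | COc1cc(C)c(OC)c(C[C@@]2(C)O[C@@H]2CC/C(C)=C/COC(C)=O)c1 | intermediate
10 | (2E)-5-{(2R,3R)-3-[(2,5-dimethoxy-3-methylphenyl)methyl]-3-methyloxiran-2-yl}-3-methylpent-2-en-1-ol | COc1cc(C)c(OC)c(C[C@@]2(C)O[C@@H]2CC/C(C)=C/CO)c1 | intermediate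
11 | methanesulfonate of 10 (allylic mesylate) | COc1cc(C)c(OC)c(C[C@@]2(C)O[C@@H]2CC/C(C)=C/COS(C)(=O)=O)c1 | intermediate
12 | (2R,3R)-3-[(3E)-5-bromo-3-methylpent-3-en-1-yl]-2-[(2,5-dimethoxy-3-methylphenyl)methyl]-2-methyloxirane | COc1cc(C)c(OC)c(C[C@@]2(C)O[C@@H]2CC/C(C)=C/CBr)c1 | intermediate
13 | dimethyl (2-oxopropyl)phosphonate | CC(=O)CP(=O)(OC)OC | starting material
14 | sodium lithium 1,3-dianion of dimethyl (2-oxopropyl)phosphonate | [Na+].[Li+].[CH2-]C(=O)[CH-]P(=O)(OC)OC | intermediate
15 | dimethyl [(5E)-8-{(2R,3R)-3-[(2,5-dimethoxy-3-methylphenyl)methyl]-3-methyloxiran-2-yl}-6-methyl-2-oxooct-5-en-1-yl]phosphonate | COc1cc(C)c(OC)c(C[C@@]2(C)O[C@@H]2CC/C(C)=C/CCC(=O)CP(=O)(OC)OC)c1 | intermediate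
16 | 3-(benzyloxy)propanal | O=CCCOCc1ccccc1 | starting material
17 | (3E,8E)-1-(benzyloxy)-11-{(2R,3R)-3-[(2,5-dimethoxy-3-methylphenyl)methyl]-3-methyloxiran-2-yl}-9-methylundeca-3,8-dien-5-one | COc1cc(C)c(OC)c(C[C@@]2(C)O[C@@H]2CC/C(C)=C/CCC(=O)/C=C/CCOCc3ccccc3)c1 | intermediate
18 | {[(4Z,8E)-1-(benzyloxy)-11-{(2R,3R)-3-[(2,5-dimethoxy-3-methylphenyl)methyl]-3-methyloxiran-2-yl}-9-methylundeca-4,8-dien-5-yl]oxy}triethylsilane | COc1cc(C)c(OC)c(C[C@@]2(C)O[C@@H]2CC/C(C)=C/CC/C(O[Si](CC)(CC)CC)=C/CCCOCc3ccccc3)c1 | intermediate
19 | (1S,4aS,5R,6R,8aR)-1-[3-(benzyloxy)propyl]-5-[(2,5-dimethoxy-3-methylphenyl)methyl]-6-hydroxy-5,8a-dimethyloctahydronaphthalen-2(1H)-one | COc1cc(C)c(OC)c(C[C@]2(C)[C@H]3CCC(=O)[C@@H](CCCOCc4ccccc4)[C@]3(C)CC[C@H]2O)c1 | intermediate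
20 | (1S,4aS,5R,6R,8aS)-1-[3-(benzyloxy)propyl]-5-[(2,5-dimethoxy-3-methylphenyl)methyl]-5,8a-dimethyl-2-(propan-2-ylidene)decahydronaphthalen-6-ol | COc1cc(C)c(OC)c(C[C@]2(C)[C@H]3CCC(=C(C)C)[C@@H](CCCOCc4ccccc4)[C@]3(C)CC[C@H]2O)c1 | intermediate
21 | (1S,4aS,5R,8aS)-1-[3-(benzyloxy)propyl]-5-[(2,5-dimethoxy-3-methylphenyl)methyl]-5,8a-dimethyl-2-(propan-2-ylidene)decahydronaphthalen-6-one | COc1cc(C)c(OC)c(C[C@]2(C)[C@H]3CCC(=C(C)C)[C@@H](CCCOCc4ccccc4)[C@]3(C)CCC2=O)c1 | intermediate
22 | (1S,4aS,5R,8aS)-1-[3-(benzyloxy)propyl]-5-[(2,5-dimethoxy-3-methylphenyl)methyl]-5,8a-dimethyl-6-methylidene-2-(propan-2-ylidene)decahydronaphthalene | COc1cc(C)c(OC)c(C[C@]2(C)[C@H]3CCC(=C(C)C)[C@@H](CCCOCc4ccccc4)[C@]3(C)CCC2=C)c1 | intermediate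
23 | 3-{(1S,4aR,5S,6R,8aR)-5-[(2,5-dimethoxy-3-methylphenyl)methyl]-5,6,8a-trimethyl-2-(propan-2-ylidene)decahydronaphthalen-1-yl}propan-1-ol | COc1cc(C)c(OC)c(C[C@]2(C)[C@H]3CCC(=C(C)C)[C@@H](CCCO)[C@]3(C)CC[C@H]2C)c1 | intermediate
24 | 3-{(1S,4aR,5S,6R,8aR)-5-[(2,5-dimethoxy-3-methylphenyl)methyl]-5,6,8a-trimethyl-2-(propan-2-ylidene)decahydronaphthalen-1-yl}propanoic acid | COc1cc(C)c(OC)c(C[C@]2(C)[C@H]3CCC(=C(C)C)[C@@H](CCC(=O)O)[C@]3(C)CC[C@H]2C)c1 | intermediate
25 | 3-{(1S,4aR,5S,6R,8aR)-5,6,8a-trimethyl-5-[(5-methyl-3,6-dioxocyclohexa-1,4-dien-1-yl)methyl]-2-(propan-2-ylidene)decahydronaphthalen-1-yl}propanoic acid | CC1=CC(=O)C=C(C[C@]2(C)[C@H]3CCC(=C(C)C)[C@@H](CCC(=O)O)[C@]3(C)CC[C@H]2C)C1=O | target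

## Step count and least certain steps

Total: 18 steps. Longest linear sequence: 16 steps (steps 3 to 18 from 4; the arene branch, steps 1, 2 and 5 to 18, is equally long).

**Step 12 (key step).** The epoxide may ionise without alkene participation and then undergo a 1,2-hydride shift to a ketone. The enol ether may lose silicon before the second C–C bond forms, so that the C-8a cation is quenched by proton loss after one ring. The arene or the benzyl ether oxygen may intercept a cation. The fallback keeps the cationic bicyclisation but replaces the silyl enol ether by a β-keto ester enol and attaches the chain afterwards; it sets out from 12 and returns at 19. Bromide 12 alkylates the dianion of methyl acetoacetate (NaH, n-BuLi, THF, 0 °C) to give methyl (6E)-9-{(2R,3R)-3-[(2,5-dimethoxy-3-methylphenyl)methyl]-3-methyloxiran-2-yl}-7-methyl-3-oxonon-6-enoate F1. Lewis acid cyclisation (SnCl4, CH2Cl2, −78 °C), terminated by the chelated β-keto ester enol, which has no geometry to control and no silyl group to lose, gives the bicyclic hydroxy β-keto ester F2. C-Alkylation of F2 at C-1 with 3-(benzyloxy)propyl iodide (Cs2CO3, DMF, 23 °C), the electrophile entering anti to the angular methyl, gives the quaternary keto ester F3. Krapcho demethoxycarbonylation (LiCl, wet DMSO, 150 °C) then gives 19, with C-1 settling into the equatorial configuration.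

**Step 6.** Oxygen transfer may be incompletely face-selective for this benzyl-substituted alkene, some epoxidation of the allylic acetate alkene may occur, and the ketone catalyst may be consumed by Baeyer–Villiger oxidation before conversion is complete. The fallback sets out from 5 and returns at 9. Sharpless asymmetric epoxidation of 5 (Ti(OiPr)4, D-(−)-diethyl tartrate, t-BuOOH, 4 Å sieves, CH2Cl2, −20 °C) gives (2E)-5-[(2R,3R)-3-(hydroxymethyl)-3-methyloxiran-2-yl]-3-methylpent-2-en-1-yl acetate F4, with regiochemistry fixed by the allylic hydroxyl. Triflation (Tf2O, 2,6-lutidine, CH2Cl2, −78 °C) gives the primary triflate F5, and copper-catalysed displacement by Grignard reagent 7 (CuBr·SMe2, Et2O, −78 °C) gives 9.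

**Step 11.** 1,2-Hydrosilylation of the carbonyl may compete, the (Z)-selectivity may erode if the enone reacts through other conformers, and the enol ether may hydrolyse on isolation. The fallback builds the enol ether by a Brook rearrangement; it sets out from 12 and returns at 19. The lithium enolate of acetyl(tert-butyl)dimethylsilane (LDA, THF, −78 °C) is alkylated by 12 to give acylsilane (4E)-1-[tert-butyl(dimethyl)silyl]-7-{(2R,3R)-3-[(2,5-dimethoxy-3-methylphenyl)methyl]-3-methyloxiran-2-yl}-5-methylhept-4-en-1-one F6. Addition of vinyllithium, Brook rearrangement in THF/HMPA and alkylation of the resulting siloxyallyl lithium with 2-(benzyloxy)ethyl iodide give the (Z)-tert-butyldimethylsilyl enol ether F7, the silyl analogue of 18. Cyclisation of F7 with MeAlCl2 as in step 12 gives 19.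

**Step 13.** Homocoupling of acetone may outrun the cross-coupling at the hindered C-2 ketone, or the ketone may simply be reduced. The fallback sets out from 19 and returns at 20. Addition of the dianion of 2-methylpropanoic acid (LDA, THF, −78 → 0 °C) gives β-hydroxy acid F8. Carboxyl-selective lactonisation (bis(2-oxo-3-oxazolidinyl)phosphinic chloride, Et3N, CH2Cl2) gives spiro β-lactone F9. Thermal loss of carbon dioxide (DMF, 150 °C) gives 20 without any possibility of alkene regioisomers.

**Step 16.** Facial selectivity of hydrogen delivery may be poor, the exocyclic alkene may migrate into ring B on palladium before reduction, and the isopropylidene may migrate or be partly saturated. The fallback sets out from 22 and returns at 23. Hydrogen-atom-transfer hydrogenation (Mn(dpm)3, PhSiH3, t-BuOOH, i-PrOH, 23 °C) reduces the 1,1-disubstituted alkene through a tertiary C-6 radical and should give the thermodynamically preferred equatorial methyl in benzyl ether F10. The benzyl group is then removed without palladium by lithium 4,4′-di-tert-butylbiphenylide (THF, −78 °C) to give 23.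

## Further compounds

F1 | step 12 | methyl (6E)-9-{(2R,3R)-3-[(2,5-dimethoxy-3-methylphenyl)methyl]-3-methyloxiran-2-yl}-7-methyl-3-oxonon-6-enoate | COc1cc(C)c(OC)c(C[C@@]2(C)O[C@@H]2CC/C(C)=C/CCC(=O)CC(=O)OC)c1
F2 | step 12 | methyl (4aS,5R,6R,8aR)-5-[(2,5-dimethoxy-3-methylphenyl)methyl]-6-hydroxy-5,8a-dimethyl-2-oxodecahydronaphthalene-1-carboxylate (C-1 unassigned, in equilibrium with its enol) | COc1cc(C)c(OC)c(C[C@]2(C)[C@H]3CCC(=O)C(C(=O)OC)[C@]3(C)CC[C@H]2O)c1
F3 | step 12 | methyl (4aS,5R,6R,8aR)-1-[3-(benzyloxy)propyl]-5-[(2,5-dimethoxy-3-methylphenyl)methyl]-6-hydroxy-5,8a-dimethyl-2-oxodecahydronaphthalene-1-carboxylate (C-1 unassigned) | COc1cc(C)c(OC)c(C[C@]2(C)[C@H]3CCC(=O)C(CCCOCc4ccccc4)(C(=O)OC)[C@]3(C)CC[C@H]2O)c1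
F4 | step 6 | (2E)-5-[(2R,3R)-3-(hydroxymethyl)-3-methyloxiran-2-yl]-3-methylpent-2-en-1-yl acetate | OC[C@@]1(C)O[C@@H]1CC/C(C)=C/COC(C)=O
F5 | step 6 | (2E)-3-methyl-5-[(2R,3R)-3-methyl-3-{[(trifluoromethanesulfonyl)oxy]methyl}oxiran-2-yl]pent-2-en-1-yl acetate | O=S(=O)(OC[C@@]1(C)O[C@@H]1CC/C(C)=C/COC(C)=O)C(F)(F)F
F6 | step 11 | (4E)-1-[tert-butyl(dimethyl)silyl]-7-{(2R,3R)-3-[(2,5-dimethoxy-3-methylphenyl)methyl]-3-methyloxiran-2-yl}-5-methylhept-4-en-1-one | COc1cc(C)c(OC)c(C[C@@]2(C)O[C@@H]2CC/C(C)=C/CCC(=O)[Si](C)(C)C(C)(C)C)c1
F7 | step 11 | tert-butyl{[(4Z,8E)-1-(benzyloxy)-11-{(2R,3R)-3-[(2,5-dimethoxy-3-methylphenyl)methyl]-3-methyloxiran-2-yl}-9-methylundeca-4,8-dien-5-yl]oxy}dimethylsilane | COc1cc(C)c(OC)c(C[C@@]2(C)O[C@@H]2CC/C(C)=C/CC/C(O[Si](C)(C)C(C)(C)C)=C/CCCOCc3ccccc3)c1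
F8 | step 13 | 2-{1-[3-(benzyloxy)propyl]-5-[(2,5-dimethoxy-3-methylphenyl)methyl]-2,6-dihydroxy-5,8a-dimethyldecahydronaphthalen-2-yl}-2-methylpropanoic acid (ring centres as in 19, C-2 unassigned) | COc1cc(C)c(OC)c(C[C@]2(C)[C@H]3CCC(O)(C(C)(C)C(=O)O)[C@@H](CCCOCc4ccccc4)[C@]3(C)CC[C@H]2O)c1
F9 | step 13 | spiro β-lactone of F8 (3,3-dimethyloxetan-2-one spiro-fused at C-2 of the decalin, ring centres as in 19) | COc1cc(C)c(OC)c(C[C@]2(C)[C@H]3CCC5(OC(=O)C5(C)C)[C@@H](CCCOCc4ccccc4)[C@]3(C)CC[C@H]2O)c1
F10 | step 16 | (1S,4aR,5S,6R,8aR)-1-[3-(benzyloxy)propyl]-5-[(2,5-dimethoxy-3-methylphenyl)methyl]-5,6,8a-trimethyl-2-(propan-2-ylidene)decahydronaphthalene | COc1cc(C)c(OC)c(C[C@]2(C)[C@H]3CCC(=C(C)C)[C@@H](CCCOCc4ccccc4)[C@]3(C)CC[C@H]2C)c1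
A1 | alternative 1 | allylic alcohol for the cyclopropanation (C-4a=C-5 double bond, hydroxyl on C-4, C-1 ketone as ethylene ketal) | COc1cc(C)c(OC)c(CC2=C3[C@@H](O)CCC4(OCCO4)[C@]3(C)CC[C@H]2C)c1
A2 | alternative 1 | cyclopropyl carbinol (methylene bridging C-5 and C-4a, hydroxyl on C-4, C-1 ketone as ethylene ketal) | COc1cc(C)c(OC)c(C[C@]23C[C@]24[C@@H](O)CCC5(OCCO5)[C@]4(C)CC[C@H]3C)c1
A3 | alternative 2 | methyl 3-[5,6,8a-trimethyl-2-(propan-2-ylidene)-5-(prop-2-yn-1-yl)decahydronaphthalen-1-yl]propanoate (configuration as in 25) | C#CC[C@]1(C)[C@H]2CCC(=C(C)C)[C@@H](CCC(=O)OC)[C@]2(C)CC[C@H]1C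
A4 | alternative 2 | pentacarbonyl[(2E)-1-methoxybut-2-en-1-ylidene]chromium | C/C=C/C(OC)=[Cr](=C=O)(=C=O)(=C=O)(=C=O)=C=O
A5 | alternative 2 | methyl 3-{5-[(2-hydroxy-5-methoxy-3-methylphenyl)methyl]-5,6,8a-trimethyl-2-(propan-2-ylidene)decahydronaphthalen-1-yl}propanoate (configuration as in 25) | COc1cc(C)c(O)c(C[C@]2(C)[C@H]3CCC(=C(C)C)[C@@H](CCC(=O)OC)[C@]3(C)CC[C@H]2C)c1
A6 | alternative 3 | (2E,8E)-7-[(2,5-dimethoxy-3-methylphenyl)methyl]-3,6,7,12-tetramethyltrideca-2,8,10,11-tetraenal (C-6 and C-7 of the chain configured as C-6 and C-5 of 25) | COc1cc(C)c(OC)c(C[C@](C)(/C=C/C=C=C(C)C)[C@H](C)CC/C(C)=C/C=O)c1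
A7 | alternative 3 | trans-fused octalin aldehyde: 5-[(2,5-dimethoxy-3-methylphenyl)methyl]-5,6,8a-trimethyl-2-(propan-2-ylidene)-1,2,4a,5,6,7,8,8a-octahydronaphthalene-1-carbaldehyde (configuration as in 25) | COc1cc(C)c(OC)c(C[C@]2(C)[C@H]3C=CC(=C(C)C)[C@@H](C=O)[C@]3(C)CC[C@H]2C)c1
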